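**Plan**

1. The target is read as the (3Z,4S)-3-arylidene-4-benzyl-γ-butyrolactone (aryl cis to the lactone C=O; ring numbered O1, C2(=O), C3, C4, C5). The retrosynthesis cuts the ring at C2–C3 and at O1–C5, so that the O1–C2(=O) unit is one molecule of CO2.
2. This leaves an acyclic (Z)-enol triflate that carries a primary tosylate. It is cut further at the enol C–O bond (back to an aryl-CH2 ketone), at C(=O)–CH2Ar (thioester plus benzylzinc) and at C4–C5 (auxiliary-controlled benzyloxymethylation).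
3. Forward, the chain is joined first (asymmetric alkylation, Fukuyama ketone synthesis) and the enol triflate is made. The only ring, the lactone, is closed last by nickel-catalysed reductive carboxylation with in-flask O-alkylation, and desilylation ends the route.
4. The feature that makes the event possible: C3 is the carbonyl carbon of a benzyl ketone in the precursor and can therefore become an sp2 alkenyl–nickel nucleophile, while C5 is a primary carbon 1,3 to it across C4, so the new carboxylate reaches it through a five-membered transition state.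
5. Stereochemistry: C4 comes from the titanium-enolate alkylation directed by (S)-4-benzyloxazolidin-2-one (named R in the open-chain compounds and S in the lactone, only because the CIP priorities change). The Z alkene comes from the aryl-conjugated Z(O)-enolate of the ketone and is carried through triflate, alkenylnickel and carboxylate with retention.

Key step: step 12

Abbreviations in names: TIPSO = triisopropylsilyloxy, TBSO = tert-butyldimethylsilyloxy.

**Route**

Step 1
Reactants: 1 3-(4-hydroxy-3-methoxyphenyl)propanoic acid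
Product: 3 3-[3-methoxy-4-(TIPSO)phenyl]propanoic acid, via silyl ester 2 (not isolated)
Conditions: TIPSCl (2.2 equiv), imidazole, DMF, 25 °C; then AcOH/THF/H2O, 25 °C
Reagents that add atoms: triisopropylsilyl chloride, CC(C)[Si](Cl)(C(C)C)C(C)C
Why: Imidazole-promoted O-silylation (silyl ether protection) takes both the phenol and the acid, and aqueous acetic acid should solvolyse only the silyl ester, which is far more labile than the aryl silyl ether; no stereocentre is involved.

Step 2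
Reactants: 3 3-[3-methoxy-4-(TIPSO)phenyl]propanoic acid; 4 (S)-4-benzyloxazolidin-2-one
Product: 6 (S)-4-benzyl-3-{3-[3-methoxy-4-(TIPSO)phenyl]propanoyl}oxazolidin-2-one, via mixed pivalic anhydride 5 (not isolated)
Conditions: PivCl, Et3N, THF, −20 °C; then 4, LiCl, −20 → 25 °C
Reagents that add atoms: none
Why: N-Acylation of the auxiliary through a mixed anhydride, in which the LiCl-activated oxazolidinone attacks the less hindered carbonyl of the pivalic anhydride; no new stereocentre.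

Step 3
Reactants: 6 (S)-4-benzyl-3-{3-[3-methoxy-4-(TIPSO)phenyl]propanoyl}oxazolidin-2-one
Product: 8 (S)-4-benzyl-3-{(2R)-2-[(benzyloxy)methyl]-3-[3-methoxy-4-(TIPSO)phenyl]propanoyl}oxazolidin-2-one, via titanium enolate 7 (not isolated)
Conditions: TiCl4 (1.05 equiv), i-Pr2NEt (1.1 equiv), CH2Cl2, 0 °C; then BnOCH2Cl (2 equiv), 0 °C
Reagents that add atoms: benzyl chloromethyl ether, ClCOCc1ccccc1
Why: Evans asymmetric alkylation, in which soft enolisation gives the chelated titanium Z-enolate whose face syn to the auxiliary benzyl group is blocked, so the benzyloxymethyl electrophile enters from the other face and sets the new centre as R, the spatial arrangement needed for C4 of the lactone.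

Step 4
Reactants: 8 (S)-4-benzyl-3-{(2R)-2-[(benzyloxy)methyl]-3-[3-methoxy-4-(TIPSO)phenyl]propanoyl}oxazolidin-2-one
Product: 9 S-ethyl (2R)-2-[(benzyloxy)methyl]-3-[3-methoxy-4-(TIPSO)phenyl]propanethioate
Conditions: EtSH (3 equiv), n-BuLi (2.5 equiv), THF, 0 °C; then 8, 0 °C; NH4Cl (aq)
Reagents that add atoms: ethanethiol, CCS
Why: Auxiliary removal by acyl substitution to a thioester, since lithium ethanethiolate adds selectively to the exocyclic imide carbonyl and is too weakly basic to disturb the α-stereocentre or the aryl silyl ether.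

Step 5
Reactants: 10 3,4-dihydroxy-5-methoxybenzaldehyde
Product: 11 3,4-bis(TBSO)-5-methoxybenzaldehyde
Conditions: TBSCl (2.5 equiv), imidazole, DMF, 25 °C
Reagents that add atoms: tert-butyldimethylsilyl chloride, CC(C)(C)[Si](C)(C)Cl
Why: Standard imidazole-promoted silylation (silyl ether protection) of both catechol hydroxyls; no stereocentre.

Step 6
Reactants: 11 3,4-bis(TBSO)-5-methoxybenzaldehyde
Product: 12 [3,4-bis(TBSO)-5-methoxyphenyl]methanol
Conditions: NaBH4, THF/MeOH, −10 °C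
Reagents that add atoms: none
Why: Hydride reduction of the aromatic aldehyde to the benzylic alcohol is fast at low temperature, so it should be complete before the para-silyloxy group can be lost.

Step 7
Reactants: 12 [3,4-bis(TBSO)-5-methoxyphenyl]methanol
Product: 14 5-(chloromethyl)-1,2-bis(TBSO)-3-methoxybenzene, via benzylic mesylate 13 (not isolated)
Conditions: MsCl, Et3N, LiCl (3 equiv), THF/DMF, 0 → 25 °C
Reagents that add atoms: lithium chloride, [Li+].[Cl-]
Why: Mesylation followed by in-flask SN2 displacement by chloride (sulfonate-to-chloride exchange) is reliable for electron-rich benzylic alcohols and avoids acid that would endanger the silyl ethers.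

Step 8
Reactants: 14 5-(chloromethyl)-1,2-bis(TBSO)-3-methoxybenzene; 9 S-ethyl (2R)-2-[(benzyloxy)methyl]-3-[3-methoxy-4-(TIPSO)phenyl]propanethioate
Product: 16 (3R)-3-[(benzyloxy)methyl]-1-[3,4-bis(TBSO)-5-methoxyphenyl]-4-[3-methoxy-4-(TIPSO)phenyl]butan-2-one, via benzylzinc chloride 15 (not isolated)
Conditions: Zn dust, LiCl, THF, 25 °C; then 9, PdCl2(PPh3)2 (5 mol%), toluene/THF, 25 °C
Reagents that add atoms: none
Why: Zinc inserts into the benzylic C–Cl bond and the benzylzinc chloride couples with the thioester under palladium catalysis (Fukuyama coupling), a neutral ketone synthesis that should neither over-add, nor epimerise the α-stereocentre, nor eliminate the β-benzyloxy group.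

Step 9
Reactants: 16 (3R)-3-[(benzyloxy)methyl]-1-[3,4-bis(TBSO)-5-methoxyphenyl]-4-[3-methoxy-4-(TIPSO)phenyl]butan-2-one
Product: 18 (1Z,3R)-3-[(benzyloxy)methyl]-1-[3,4-bis(TBSO)-5-methoxyphenyl]-4-[3-methoxy-4-(TIPSO)phenyl]but-1-en-2-yl trifluoromethanesulfonate, via potassium enolate 17 (not isolated)
Conditions: KN(SiMe3)2 (1.05 equiv), THF, −78 °C; then PhNTf2, −78 → −20 °C
Reagents that add atoms: N-phenylbis(trifluoromethanesulfonimide), O=S(=O)(N(c1ccccc1)S(=O)(=O)C(F)(F)F)C(F)(F)F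
Why: Enol triflate formation, in which the far more acidic benzylic CH2 is deprotonated to the aryl-conjugated enolate, this prefers the Z(O) geometry (oxygen cis to the aryl group, away from the branched C3 substituent), and O-sulfonylation fixes that geometry, which becomes the Z geometry of the target.

Step 10
Reactants: 18 (1Z,3R)-3-[(benzyloxy)methyl]-1-[3,4-bis(TBSO)-5-methoxyphenyl]-4-[3-methoxy-4-(TIPSO)phenyl]but-1-en-2-yl trifluoromethanesulfonate
Product: 19 (1Z,3R)-1-[3,4-bis(TBSO)-5-methoxyphenyl]-3-(hydroxymethyl)-4-[3-methoxy-4-(TIPSO)phenyl]but-1-en-2-yl trifluoromethanesulfonate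
Conditions: BCl3 (3 equiv), C6HMe5 (3 equiv), CH2Cl2, −78 → −40 °C; then H2O
Reagents that add atoms: none
Why: Lewis-acid debenzylation with a cation scavenger, in which BCl3 cleaves the alkyl benzyl ether at low temperature while pentamethylbenzene traps the benzyl cation, conditions under which aryl silyl ethers, aryl methyl ethers and the enol triflate should persist (hydrogenolysis is excluded by the alkene).

Step 11
Reactants: 19 (1Z,3R)-1-[3,4-bis(TBSO)-5-methoxyphenyl]-3-(hydroxymethyl)-4-[3-methoxy-4-(TIPSO)phenyl]but-1-en-2-yl trifluoromethanesulfonate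
Product: 20 (1Z,3R)-1-[3,4-bis(TBSO)-5-methoxyphenyl]-4-[3-methoxy-4-(TIPSO)phenyl]-3-[(tosyloxy)methyl]but-1-en-2-yl trifluoromethanesulfonate
Conditions: TsCl, Et3N, DMAP (10 mol%), CH2Cl2, 0 → 25 °C
Reagents that add atoms: p-toluenesulfonyl chloride, Cc1ccc(S(=O)(=O)Cl)cc1
Why: Tosylate formation on the primary alcohol turns C5 into the electrophile for the ring closure, and the amine base is too weak to touch the enol triflate or the stereocentre.

Step 12
Reactants: 20 (1Z,3R)-1-[3,4-bis(TBSO)-5-methoxyphenyl]-4-[3-methoxy-4-(TIPSO)phenyl]-3-[(tosyloxy)methyl]but-1-en-2-yl trifluoromethanesulfonate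
Product: 22 (3Z,4S)-3-[3,4-bis(TBSO)-5-methoxybenzylidene]-4-[3-methoxy-4-(TIPSO)benzyl]dihydrofuran-2(3H)-one, via manganese carboxylate 21 (not isolated)
Conditions: CO2 (1 atm), NiBr2(dme) (10 mol%), 2,2'-bipyridine (12 mol%), Mn powder (3 equiv), DMA, 25 °C; then 50 °C; 1 M HCl work-up
Reagents that add atoms: carbon dioxide, O=C=O
Why: Zerovalent nickel–bipyridine inserts into the alkenyl C–OTf bond with retention, Mn reduces the resulting alkenylnickel species to a monovalent alkenylnickel, and this adds through its Ni–C(sp2) bond to CO2, again with retention, to give the (Z)-carboxylate 21. The closest known reaction type is the nickel-catalysed reductive carboxylation of alkenyl triflates with CO2 and Mn, combined with the ordinary O-alkylation of a carboxylate by a primary sulfonate. The lactone ring closes by 5-exo-tet SN2 attack of a carboxylate oxygen on C5, so C2–C3 and O1–C5 are both made in the same flask and the ring oxygen is a CO2 oxygen. No stereocentre is created: C4 takes part in no bond that is made or broken and the medium contains no base, so its configuration from step 3 is carried through, and the Z geometry is that of the enol triflate. The step needs chemoselectivity for C(sp2)–OTf over the C(sp3)–OTs and aryl C–O bonds and retention of the alkene geometry; the first should follow from the far faster oxidative addition of an alkenyl triflate to zerovalent nickel in the absence of iodide, the second from the configurational stability of σ-alkenylnickel intermediates. Closure is favoured because the carboxylate on C3 and the CH2OTs group on C4 are held 1,3 to each other and no competing nucleophile is present.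

Step 13
Reactants: 22 (3Z,4S)-3-[3,4-bis(TBSO)-5-methoxybenzylidene]-4-[3-methoxy-4-(TIPSO)benzyl]dihydrofuran-2(3H)-one
Product: 23 (3Z,4S)-3-(3,4-dihydroxy-5-methoxybenzylidene)-4-(4-hydroxy-3-methoxybenzyl)dihydrofuran-2(3H)-one
Conditions: Bu4NF (3.5 equiv), AcOH (4 equiv), THF, 0 °C, argon, dark
Reagents that add atoms: none
Why: Fluoride-mediated desilylation removes all three aryl silyl ethers, and the acetic acid buffer keeps the medium non-basic, so the phenolates are protonated at once and neither the Z alkene nor the allylic C4 centre should isomerise.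

**Compound list**

1 | 3-(4-hydroxy-3-methoxyphenyl)propanoic acid | COc1cc(CCC(=O)O)ccc1O | starting material
2 | triisopropylsilyl 3-[3-methoxy-4-(TIPSO)phenyl]propanoate (not isolated) | COc1cc(CCC(=O)O[Si](C(C)C)(C(C)C)C(C)C)ccc1O[Si](C(C)C)(C(C)C)C(C)C | intermediate
3 | 3-[3-methoxy-4-(TIPSO)phenyl]propanoic acid | COc1cc(CCC(=O)O)ccc1O[Si](C(C)C)(C(C)C)C(C)C | intermediate
4 | (S)-4-benzyloxazolidin-2-one | O=C1N[C@@H](Cc2ccccc2)CO1 | starting material
5 | 3-[3-methoxy-4-(TIPSO)phenyl]propanoic pivalic anhydride (not isolated) | COc1cc(CCC(=O)OC(=O)C(C)(C)C)ccc1O[Si](C(C)C)(C(C)C)C(C)C | intermediate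
6 | (S)-4-benzyl-3-{3-[3-methoxy-4-(TIPSO)phenyl]propanoyl}oxazolidin-2-one | COc1cc(CCC(=O)N2[C@@H](Cc3ccccc3)COC2=O)ccc1O[Si](C(C)C)(C(C)C)C(C)C | intermediate
7 | trichlorotitanium (Z)-enolate of 6 (not isolated) | COc1cc(C/C=C(\O[Ti](Cl)(Cl)Cl)N2[C@@H](Cc3ccccc3)COC2=O)ccc1O[Si](C(C)C)(C(C)C)C(C)C | intermediate
8 | (S)-4-benzyl-3-{(2R)-2-[(benzyloxy)methyl]-3-[3-methoxy-4-(TIPSO)phenyl]propanoyl}oxazolidin-2-one | COc1cc(C[C@@H](C(=O)N2[C@@H](Cc3ccccc3)COC2=O)COCc2ccccc2)ccc1O[Si](C(C)C)(C(C)C)C(C)C | intermediate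
9 | S-ethyl (2R)-2-[(benzyloxy)methyl]-3-[3-methoxy-4-(TIPSO)phenyl]propanethioate | COc1cc(C[C@@H](C(=O)SCC)COCc2ccccc2)ccc1O[Si](C(C)C)(C(C)C)C(C)C | intermediate
10 | 3,4-dihydroxy-5-methoxybenzaldehyde | COc1cc(C=O)cc(O)c1O | starting material
11 | 3,4-bis(TBSO)-5-methoxybenzaldehyde | COc1cc(C=O)cc(O[Si](C)(C)C(C)(C)C)c1O[Si](C)(C)C(C)(C)C | intermediate
12 | [3,4-bis(TBSO)-5-methoxyphenyl]methanol | COc1cc(CO)cc(O[Si](C)(C)C(C)(C)C)c1O[Si](C)(C)C(C)(C)C | intermediate
13 | 3,4-bis(TBSO)-5-methoxybenzyl methanesulfonate (not isolated) | COc1cc(COS(C)(=O)=O)cc(O[Si](C)(C)C(C)(C)C)c1O[Si](C)(C)C(C)(C)C | intermediate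
14 | 5-(chloromethyl)-1,2-bis(TBSO)-3-methoxybenzene | COc1cc(CCl)cc(O[Si](C)(C)C(C)(C)C)c1O[Si](C)(C)C(C)(C)C | intermediate
15 | [3,4-bis(TBSO)-5-methoxybenzyl]zinc chloride (not isolated) | COc1cc(C[Zn]Cl)cc(O[Si](C)(C)C(C)(C)C)c1O[Si](C)(C)C(C)(C)C | intermediate
16 | (3R)-3-[(benzyloxy)methyl]-1-[3,4-bis(TBSO)-5-methoxyphenyl]-4-[3-methoxy-4-(TIPSO)phenyl]butan-2-one | COc1cc(C[C@@H](C(=O)Cc2cc(O[Si](C)(C)C(C)(C)C)c(O[Si](C)(C)C(C)(C)C)c(OC)c2)COCc2ccccc2)ccc1O[Si](C(C)C)(C(C)C)C(C)C | intermediate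
17 | potassium (1Z,3R)-3-[(benzyloxy)methyl]-1-[3,4-bis(TBSO)-5-methoxyphenyl]-4-[3-methoxy-4-(TIPSO)phenyl]but-1-en-2-olate (not isolated) | COc1cc(C[C@@H](/C([O-])=C/c2cc(O[Si](C)(C)C(C)(C)C)c(O[Si](C)(C)C(C)(C)C)c(OC)c2)COCc2ccccc2)ccc1O[Si](C(C)C)(C(C)C)C(C)C.[K+] | intermediate
18 | (1Z,3R)-3-[(benzyloxy)methyl]-1-[3,4-bis(TBSO)-5-methoxyphenyl]-4-[3-methoxy-4-(TIPSO)phenyl]but-1-en-2-yl trifluoromethanesulfonate | COc1cc(C[C@@H](/C(OS(=O)(=O)C(F)(F)F)=C/c2cc(O[Si](C)(C)C(C)(C)C)c(O[Si](C)(C)C(C)(C)C)c(OC)c2)COCc2ccccc2)ccc1O[Si](C(C)C)(C(C)C)C(C)C | intermediate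
19 | (1Z,3R)-1-[3,4-bis(TBSO)-5-methoxyphenyl]-3-(hydroxymethyl)-4-[3-methoxy-4-(TIPSO)phenyl]but-1-en-2-yl trifluoromethanesulfonate | COc1cc(C[C@@H](/C(OS(=O)(=O)C(F)(F)F)=C/c2cc(O[Si](C)(C)C(C)(C)C)c(O[Si](C)(C)C(C)(C)C)c(OC)c2)CO)ccc1O[Si](C(C)C)(C(C)C)C(C)C | intermediate
20 | (1Z,3R)-1-[3,4-bis(TBSO)-5-methoxyphenyl]-4-[3-methoxy-4-(TIPSO)phenyl]-3-[(tosyloxy)methyl]but-1-en-2-yl trifluoromethanesulfonate | COc1cc(C[C@@H](/C(OS(=O)(=O)C(F)(F)F)=C/c2cc(O[Si](C)(C)C(C)(C)C)c(O[Si](C)(C)C(C)(C)C)c(OC)c2)COS(=O)(=O)c2ccc(C)cc2)ccc1O[Si](C(C)C)(C(C)C)C(C)C | intermediate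
21 | divalent manganese triflate salt of (2Z)-3-[3,4-bis(TBSO)-5-methoxyphenyl]-2-{(2S)-1-[3-methoxy-4-(TIPSO)phenyl]-3-(tosyloxy)propan-2-yl}prop-2-enoate (not isolated) | COc1cc(C[C@@H](/C(C(=O)[O-])=C/c2cc(O[Si](C)(C)C(C)(C)C)c(O[Si](C)(C)C(C)(C)C)c(OC)c2)COS(=O)(=O)c2ccc(C)cc2)ccc1O[Si](C(C)C)(C(C)C)C(C)C.[Mn+2].[O-]S(=O)(=O)C(F)(F)F | intermediate
22 | (3Z,4S)-3-[3,4-bis(TBSO)-5-methoxybenzylidene]-4-[3-methoxy-4-(TIPSO)benzyl]dihydrofuran-2(3H)-one | COc1cc(C[C@@H]2COC(=O)/C2=C\c2cc(O[Si](C)(C)C(C)(C)C)c(O[Si](C)(C)C(C)(C)C)c(OC)c2)ccc1O[Si](C(C)C)(C(C)C)C(C)C | intermediate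
23 | (3Z,4S)-3-(3,4-dihydroxy-5-methoxybenzylidene)-4-(4-hydroxy-3-methoxybenzyl)dihydrofuran-2(3H)-one | COc1cc(C[C@@H]2COC(=O)/C2=C\c2cc(O)c(O)c(OC)c2)ccc1O | target

**Step count and risks**

Total steps: 13. Longest linear sequence: 10 (steps 1–4 and 8–13); steps 5–7 prepare the second aryl fragment.

Steps most likely to fail:

Step 12. What may go wrong is partial loss of the Z geometry at the alkenylnickel stage, hydrodetriflation by adventitious proton sources, or nickel activation of the tosylate before carboxylation. The fallback is a polar organolithium route that keeps the CO2 stitch, setting out from alcohol 19 and coming back at lactone 22. Compound 19 is treated with PPh3 and N-chlorosuccinimide (CH2Cl2, 0 °C, Appel-type chlorination) to give the primary chloride (1Z,3S)-1-[3,4-bis(TBSO)-5-methoxyphenyl]-3-(chloromethyl)-4-[3-methoxy-4-(TIPSO)phenyl]but-1-en-2-yl trifluoromethanesulfonate F1. Pd(PPh3)4, Me6Sn2 and LiCl (THF, 60 °C) should exchange the triflate for trimethylstannyl with retention to give the alkenylstannane F2. MeLi (THF, −78 °C) should give the configurationally stable alkenyllithium F3 (not isolated; a primary chloride is tolerated at this temperature), CO2 converts it into the lithium carboxylate F4 (not isolated), and warming in THF/DMF with catalytic NaI at 60 °C closes the lactone 22 by the same 5-exo-tet O-alkylation.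

Step 9. What may go wrong is proton exchange between the benzylic enolate and unreacted ketone, which would epimerise C3 or expel benzyl alcoholate by β-elimination, incomplete Z selectivity in the O-sulfonylation, or anti-elimination of triflate to the alkyne by excess base. The fallback is soft enolisation in two operations, from ketone 16 back to triflate 18. Me3SiOTf and Et3N (CH2Cl2, 0 °C), an amine base that cannot deprotonate C3, should give the aryl-conjugated (1Z,3R)-trimethylsilyl enol ether F5, which is isolated so that its geometry can be checked. MeLi (THF, 0 °C) then releases the lithium (Z)-enolate F6 (not isolated) regiospecifically, and PhNTf2 converts it into 18.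

Step 10. What may go wrong is Lewis-acid cleavage of aryl silyl or methyl ethers, or Friedel–Crafts benzylation of the electron-rich rings, in competition with the debenzylation. The fallback moves the debenzylation in front of the alkene, from ketone 16 back to alcohol 19. Hydrogenolysis (H2, Pd(OH)2/C, EtOAc) gives the β-hydroxy ketone F7, and Et3SiCl with imidazole gives the triethylsilyl ether F8. KN(SiMe3)2 and PhNTf2 as in step 9 give, through the potassium enolate F9 (not isolated), the (Z)-enol triflate F10. Pyridinium p-toluenesulfonate in MeOH at 0 °C then removes the alkyl triethylsilyl ether selectively in the presence of the aryl silyl ethers to give 19.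

**Further compounds**

F1 | step 12 | (1Z,3S)-1-[3,4-bis(TBSO)-5-methoxyphenyl]-3-(chloromethyl)-4-[3-methoxy-4-(TIPSO)phenyl]but-1-en-2-yl trifluoromethanesulfonate | COc1cc(C[C@@H](/C(OS(=O)(=O)C(F)(F)F)=C/c2cc(O[Si](C)(C)C(C)(C)C)c(O[Si](C)(C)C(C)(C)C)c(OC)c2)CCl)ccc1O[Si](C(C)C)(C(C)C)C(C)C
F2 | step 12 | {(1Z,3R)-1-[3,4-bis(TBSO)-5-methoxyphenyl]-3-(chloromethyl)-4-[3-methoxy-4-(TIPSO)phenyl]but-1-en-2-yl}trimethylstannane | COc1cc(C[C@@H](/C([Sn](C)(C)C)=C/c2cc(O[Si](C)(C)C(C)(C)C)c(O[Si](C)(C)C(C)(C)C)c(OC)c2)CCl)ccc1O[Si](C(C)C)(C(C)C)C(C)C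
F3 | step 12 | {(1E,3S)-1-[3,4-bis(TBSO)-5-methoxyphenyl]-3-(chloromethyl)-4-[3-methoxy-4-(TIPSO)phenyl]but-1-en-2-yl}lithium, lithium cis to the aryl group (not isolated) | COc1cc(C[C@@H](/C([Li])=C/c2cc(O[Si](C)(C)C(C)(C)C)c(O[Si](C)(C)C(C)(C)C)c(OC)c2)CCl)ccc1O[Si](C(C)C)(C(C)C)C(C)C
F4 | step 12 | lithium (2Z)-3-[3,4-bis(TBSO)-5-methoxyphenyl]-2-{(2S)-1-chloro-3-[3-methoxy-4-(TIPSO)phenyl]propan-2-yl}prop-2-enoate (not isolated) | COc1cc(C[C@@H](/C(C(=O)[O-])=C/c2cc(O[Si](C)(C)C(C)(C)C)c(O[Si](C)(C)C(C)(C)C)c(OC)c2)CCl)ccc1O[Si](C(C)C)(C(C)C)C(C)C.[Li+]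
F5 | step 9 | {[(1Z,3R)-3-[(benzyloxy)methyl]-1-[3,4-bis(TBSO)-5-methoxyphenyl]-4-[3-methoxy-4-(TIPSO)phenyl]but-1-en-2-yl]oxy}trimethylsilane | COc1cc(C[C@@H](/C(O[Si](C)(C)C)=C/c2cc(O[Si](C)(C)C(C)(C)C)c(O[Si](C)(C)C(C)(C)C)c(OC)c2)COCc2ccccc2)ccc1O[Si](C(C)C)(C(C)C)C(C)C
F6 | step 9 | lithium (1Z,3R)-3-[(benzyloxy)methyl]-1-[3,4-bis(TBSO)-5-methoxyphenyl]-4-[3-methoxy-4-(TIPSO)phenyl]but-1-en-2-olate (not isolated) | COc1cc(C[C@@H](/C([O-])=C/c2cc(O[Si](C)(C)C(C)(C)C)c(O[Si](C)(C)C(C)(C)C)c(OC)c2)COCc2ccccc2)ccc1O[Si](C(C)C)(C(C)C)C(C)C.[Li+]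
F7 | step 10 | (3R)-1-[3,4-bis(TBSO)-5-methoxyphenyl]-3-(hydroxymethyl)-4-[3-methoxy-4-(TIPSO)phenyl]butan-2-one | COc1cc(C[C@@H](C(=O)Cc2cc(O[Si](C)(C)C(C)(C)C)c(O[Si](C)(C)C(C)(C)C)c(OC)c2)CO)ccc1O[Si](C(C)C)(C(C)C)C(C)C
F8 | step 10 | (3R)-1-[3,4-bis(TBSO)-5-methoxyphenyl]-4-[3-methoxy-4-(TIPSO)phenyl]-3-[(triethylsilyloxy)methyl]butan-2-one | COc1cc(C[C@@H](C(=O)Cc2cc(O[Si](C)(C)C(C)(C)C)c(O[Si](C)(C)C(C)(C)C)c(OC)c2)CO[Si](CC)(CC)CC)ccc1O[Si](C(C)C)(C(C)C)C(C)C
F9 | step 10 | potassium (1Z,3R)-1-[3,4-bis(TBSO)-5-methoxyphenyl]-4-[3-methoxy-4-(TIPSO)phenyl]-3-[(triethylsilyloxy)methyl]but-1-en-2-olate (not isolated) | COc1cc(C[C@@H](/C([O-])=C/c2cc(O[Si](C)(C)C(C)(C)C)c(O[Si](C)(C)C(C)(C)C)c(OC)c2)CO[Si](CC)(CC)CC)ccc1O[Si](C(C)C)(C(C)C)C(C)C.[K+]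
F10 | step 10 | (1Z,3R)-1-[3,4-bis(TBSO)-5-methoxyphenyl]-4-[3-methoxy-4-(TIPSO)phenyl]-3-[(triethylsilyloxy)methyl]but-1-en-2-yl trifluoromethanesulfonate | COc1cc(C[C@@H](/C(OS(=O)(=O)C(F)(F)F)=C/c2cc(O[Si](C)(C)C(C)(C)C)c(O[Si](C)(C)C(C)(C)C)c(OC)c2)CO[Si](CC)(CC)CC)ccc1O[Si](C(C)C)(C(C)C)C(C)C
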